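The readings were computed with made-up constants, noise included.

- The reading at 15 h turns on the slow molecule: how far has the right-handed substrate gone by then?

| setting | west | south-east | flask |
|---|---|---|---|
| left-handed substrate | 0.047 M | 0.031 M | 0.047 M |
| right-handed substrate | 0.047 M | 0.031 M | 0.047 M |
| gas | 18 mM (held) | 18 mM (held) | 18 mM (held) |
| precatalyst | 7 mM | 7 mM | 7.0 mM |
| remark | the very flask that is asked about, followed so far | run made earlier |  |
| time |  |  | 15 h |

- west (time / h: left-handed product / %, right-handed product / %): 0.667: 6.5, 1.4; 1.00: 8.8, 0.3; 1.50: 15.8, 0; 2.50: 26.9, 0; 5.00: 43.5, 4.0; 8.00: 47.5, 3.9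
- south-east (time / h: left-handed product / %, right-handed product / %): 0.833: 6.7, 0.5; 1.33: 13.3, 0; 2.50: 29.5, 1.3; 4.00: 38.7, 2.8; 6.00: 50.0, 2.2; 10.0: 48.1, 6.3

(readings scatter by 1 percentage point)

- catalyst is single-handed; left-handed substrate and right-handed substrate are mirror images of each other, charged as a racemate, each of them at the stated concentration
- at the start none of reagent is dissolved
- the analysis behind the earlier runs scatters by 1 percentage point, standard deviation
- candidate steps: reagent + catalyst + left-handed substrate -> catalyst + left-handed product; reagent + catalyst + right-handed substrate -> catalyst + right-handed product; precatalyst -> catalyst; reagent -> decomposition product; gas <-> reagent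
- an excess is the difference of the two amounts in percent of their sum
- an excess is below zero if the other one leads

- excess of left-handed product over right-handed product in the product at 1.5 h
- excess of left-handed product over right-handed product in the product at 15 h
- part of the left-handed substrate and right-handed substrate charged together that has reacted at 15 h

- The last readings of both runs give 0.0120 h⁻¹, the hourly risk, the chance per hour that one right-handed molecule reacts. I treat it as steady and the same at both charges (pseudo-first-order), since the percent curves run close.
- Between 2.50 h and 5.00 h, the west run gives a left-handed molecule a risk of 0.507 h⁻¹. The selectivity factor is therefore 42.3, and the early excess should be near 95.4%.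
- Turn the question round: for the excess to sink to a third, half of the right-handed substrate must react by 15 h. That needs a risk of 0.0462 h⁻¹, and the risk read from the two runs is 3.85 times lower.
- My reckoning for 15 h leaves 0.0498% of the left-handed charge and adds 8.23% of right-handed product, so the excess is 71.7% and 58.2% has reacted.
- The forecast gives 92%, 69% and 59%, from “a selectivity of about 30”, so its late excess is lower than mine.
- The flask gives 95.1%, 75.2% and 57.0%.

    reagent + catalyst + left-handed substrate → catalyst + left-handed product (k = 1.20 M⁻² s⁻¹)
    reagent + catalyst + right-handed substrate → catalyst + right-handed product (k = 0.0250 M⁻² s⁻¹)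
    precatalyst → catalyst (k = 5.30 × 10⁻⁴ s⁻¹)
    reagent → decomposition product (k = 3.10 × 10⁻⁷ s⁻¹)
    gas ⇌ reagent, rate k5*(csat - [reagent]) (kL = 8.70 × 10⁻⁴ s⁻¹)

- In this flask 86% of the right-handed charge remains at 15 h, a risk of 0.0102 h⁻¹. A neighbouring flask holds 0.018 M of precatalyst, 2.57 times this flask's charge. Multiplying the risk by that factor leaves 67.6% of the right-handed charge, and the neighbouring flask stands at 68% at 15 h, with an excess of 51.3% and 66.1% reacted.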